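Retrosynthesis (labdane numbering C1–C20 throughout): the C2 acetate and the 2,3-acetonide come off last; then C8–C17 is cut (methyl onto a Δ7 enol triflate), then C9–C11 (side chain onto a C8 enolate), then C6–C7 and C5–C10 together, which opens ring B and ring A at once to an open-chain triene.
Enabling feature: ring B is a cyclohexene whose C8 can carry oxygen, so C7=C8(OSi)–C9=C10 is a 2-silyloxy diene and C5=C6 is a vinyl group on the quaternary C4; the four-atom tether C1–C4 between them carries the gem-dimethyl group and the cis-2,3-diol as an acetonide.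
Forward: the triene is built linearly from acrolein, prenylmagnesium chloride, acetylide, AlMe3 and N-methoxy-N-methylacetamide; one thermal intramolecular Diels–Alder reaction closes ring A and ring B together; the side chain, C17, deprotection and the acetate follow.
Stereochemistry: C2/C3 from a Sharpless kinetic resolution (erythro epoxy alcohol); C5/C10 from the cycloaddition under control of the dioxolane; C9 by equilibration next to the C8 ketone; C13 from catalytic desymmetrisation of 3-methylglutaric anhydride; the E-alkene from syn-carboalumination.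

Key step: step 11

Assumption: (DHQD)2AQN is taken to deliver the (S)-hemiester; if the sense of induction is the reverse, the pseudo-enantiomeric (DHQ)2AQN takes its place and nothing else changes.

Step 1
Reactants: 1 3-methylglutaric anhydride
Product: 2 (S)-5-methoxy-3-methyl-5-oxopentanoic acid
Conditions: MeOH (10 equiv), (DHQD)2AQN (0.1 equiv), Et2O, −40 °C
Reagents that add atoms: methanol (CO)
Why: Cinchona-alkaloid-catalysed enantioselective alcoholysis (desymmetrisation) of a prochiral cyclic anhydride, in which the catalyst distinguishes the enantiotopic carbonyl groups and so sets C13.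

Step 2
Reactants: 2 (S)-5-methoxy-3-methyl-5-oxopentanoic acid
Product: 3 methyl (S)-5-hydroxy-3-methylpentanoate
Conditions: BH3·SMe2, THF, 0 °C → rt; crude product used at once (it lactonises on standing)
Reagents that add atoms: none
Why: Chemoselective borane reduction of a carboxylic acid beside a methyl ester, which leaves C13 untouched.

Step 3
Reactants: 3 methyl (S)-5-hydroxy-3-methylpentanoate
Product: 4 methyl (R)-5-iodo-3-methylpentanoate
Conditions: I2, PPh3, imidazole, CH2Cl2, 0 °C
Reagents that add atoms: iodine (II)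
Why: Appel-type iodination of the primary alcohol; the centre is not touched and only its descriptor changes because iodine outranks the ester branch.

Step 4
Reactants: 5 acrolein, 6 prenylmagnesium chloride (3-methylbut-2-en-1-ylmagnesium chloride)
Product: 7 rac-4,4-dimethylhexa-1,5-dien-3-ol
Conditions: THF, −78 → 0 °C; aq. NH4Cl
Reagents that add atoms: none
Why: 1,2-Addition of an allylic Grignard reagent with allylic transposition (SE2′, γ-attack) gives the reverse-prenyl carbinol with C4 quaternary, racemic at C3.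

Step 5
Reactants: 7 rac-4,4-dimethylhexa-1,5-dien-3-ol
Product: 8 (S)-2,2-dimethyl-1-[(R)-oxiran-2-yl]but-3-en-1-ol
Conditions: Ti(OiPr)4 (0.2 equiv), L-(+)-diisopropyl tartrate (0.25 equiv), t-BuOOH (0.55 equiv), 4 Å MS, CH2Cl2, −20 °C; unreacted (S)-7 is separated
Reagents that add atoms: tert-butyl hydroperoxide (CC(C)(C)OO)
Why: Sharpless asymmetric epoxidation in kinetic-resolution mode: the L-(+)-tartrate catalyst should epoxidise only the allylic vinyl group of the (R)-alcohol, from the face that gives the erythro epoxy alcohol, so C2 (R) and C3 (S) are both fixed here.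

Step 6
Reactants: 8 (S)-2,2-dimethyl-1-[(R)-oxiran-2-yl]but-3-en-1-ol, 9 lithium acetylide ethylenediamine complex
Product: 10 (4S,5R)-3,3-dimethyloct-1-en-7-yne-4,5-diol
Conditions: 9 (3 equiv), DMSO, rt; aq. NH4Cl
Reagents that add atoms: none
Why: SN2 opening of the terminal epoxide at C1 by acetylide (epoxide alkynylation); the C2–O bond is not broken, so C2 keeps its configuration.

Step 7
Reactants: 10 (4S,5R)-3,3-dimethyloct-1-en-7-yne-4,5-diol
Product: 11 (4S,5R)-2,2-dimethyl-4-(2-methylbut-3-en-2-yl)-5-(prop-2-yn-1-yl)-1,3-dioxolane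
Conditions: Me2C(OMe)2, PPTS (0.05 equiv), CH2Cl2, rt
Reagents that add atoms: 2,2-dimethoxypropane (COC(C)(C)OC)
Why: Acid-catalysed transketalisation (acetonide protection) ties the erythro diol into the cis-dioxolane that later steers the cycloaddition.

Step 8
Reactants: 11 (4S,5R)-2,2-dimethyl-4-(2-methylbut-3-en-2-yl)-5-(prop-2-yn-1-yl)-1,3-dioxolane
Product: 13 (4R,5S)-4-[(E)-3-iodo-2-methylprop-2-en-1-yl]-2,2-dimethyl-5-(2-methylbut-3-en-2-yl)-1,3-dioxolane, via dimethylalkenylalane 12 (not isolated)
Conditions: AlMe3 (2.5 equiv), Cp2ZrCl2 (0.2 equiv), CH2Cl2, 0 °C → rt; then I2, THF, −30 °C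
Reagents that add atoms: trimethylaluminium (C[Al](C)C), iodine (II)
Why: Negishi zirconium-catalysed syn-carboalumination of the terminal alkyne (methyl to C10, aluminium to C9) and iodinolysis with retention give the E-alkene in which C1 is trans to iodine.

Step 9
Reactants: 13 (4R,5S)-4-[(E)-3-iodo-2-methylprop-2-en-1-yl]-2,2-dimethyl-5-(2-methylbut-3-en-2-yl)-1,3-dioxolane, 14 N-methoxy-N-methylacetamide
Product: 16 (E)-5-[(4R,5S)-2,2-dimethyl-5-(2-methylbut-3-en-2-yl)-1,3-dioxolan-4-yl]-4-methylpent-3-en-2-one, via alkenyllithium 15 (not isolated)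
Conditions: t-BuLi (2 equiv), Et2O, −78 °C; then 14, −78 → 0 °C; aq. NH4Cl
Reagents that add atoms: none
Why: Lithium–iodine exchange with retention of alkene geometry and Weinreb ketone synthesis (stable chelated adduct, no over-addition) give the E-enone with C1 trans to C8.

Step 10
Reactants: 16 (E)-5-[(4R,5S)-2,2-dimethyl-5-(2-methylbut-3-en-2-yl)-1,3-dioxolan-4-yl]-4-methylpent-3-en-2-one
Product: 17 tert-butyl({(3E)-5-[(4R,5S)-2,2-dimethyl-5-(2-methylbut-3-en-2-yl)-1,3-dioxolan-4-yl]-4-methylpenta-1,3-dien-2-yl}oxy)dimethylsilane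
Conditions: TBSOTf, Et3N, CH2Cl2, 0 °C; filtration through Et3N-deactivated silica
Reagents that add atoms: tert-butyldimethylsilyl triflate (CC(C)(C)[Si](C)(C)OS(=O)(=O)C(F)(F)F)
Why: Soft enolisation and O-silylation at the α′-methyl group of the methyl ketone give the cross-conjugated 2-silyloxy-1,3-diene (standard silyl dienol ether synthesis).

Step 11
Reactants: 17 tert-butyl({(3E)-5-[(4R,5S)-2,2-dimethyl-5-(2-methylbut-3-en-2-yl)-1,3-dioxolan-4-yl]-4-methylpenta-1,3-dien-2-yl}oxy)dimethylsilane
Product: 18 8-(tert-butyldimethylsilyloxy)-2α,3α-(isopropylidenedioxy)-4,4,10β-trimethyl-5αH-Δ8(9)-octalin (trans-fused; labdane numbering; C11–C17 absent)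
Conditions: toluene (0.01 M), BHT (0.1 equiv), Et3N (0.2 equiv), sealed tube, 200 °C
Reagents that add atoms: none
Why: Thermal intramolecular Diels–Alder reaction of a 1,7,9-decatriene (type 1): the diene C7=C8(OTBS)–C9=C10 and the vinyl group C5=C6 on quaternary C4 join in one concerted suprafacial [4+2] event that forms C6–C7 and C5–C10 and leaves the C8=C9 silyl enol ether. The closest known reaction type is the cycloaddition of 2-silyloxy-1,7,9-decatrienes with unactivated terminal alkenes to trans-decalin enol ethers; ring B closes as the six-membered cycloadduct ring (C5–C6–C7–C8–C9–C10) and ring A as the six-membered tether ring (C10–C1–C2–C3–C4–C5) through the ring-fusion bond. C5 and C10 arise together: the E geometry of C9=C10 places the tether outside and the C10 methyl inside, and the anti transition state, in which the bulky C4 centre points away from the diene (tether exo), should give the trans fusion with H-5 anti to the C10 methyl. Their absolute sense comes from the cis-dioxolane at C2/C3: in the chair-like anti transition state on the desired diene face C2–O is equatorial and C3–O axial, whereas the other face would push C2–O axial against the axial methyl groups at C10 and C4. The step needs anti over syn selectivity, diastereofacial control and a cycloaddition that outruns loss of the dienol ether; the gem-dimethyl group and the cis-fused acetonide hold the two ends together, the [1,5]-hydrogen shift of the inside methyl is reversible and drains nothing, and the regiochemistry is fixed by the tether length.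

Step 12
Reactants: 18 8-(tert-butyldimethylsilyloxy)-2α,3α-(isopropylidenedioxy)-4,4,10β-trimethyl-5αH-Δ8(9)-octalin, 4 methyl (R)-5-iodo-3-methylpentanoate
Product: 21 methyl (13S)-2α,3α-(isopropylidenedioxy)-8-oxo-17-norlabdan-15-oate (9β side chain), via ammonium enolate 19 (not isolated), via 9-epimeric ketone 20 (not isolated)
Conditions: anhydrous BnMe3N+F− (1.5 equiv), 4 (2 equiv), 4 Å MS, THF, 0 °C → rt; then NaOMe (0.2 equiv), MeOH, rt
Reagents that add atoms: none
Why: Fluoride-mediated regiospecific enolate alkylation: desilylation gives only the C8(O)=C9 enolate, which is C-alkylated at C9 by the primary iodide, and base equilibration α to the ketone then sets C9 with the side chain equatorial (β, cis to the C10 methyl).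

Step 13
Reactants: 21 methyl (13S)-2α,3α-(isopropylidenedioxy)-8-oxo-17-norlabdan-15-oate
Product: 23 methyl (13S)-2α,3α-(isopropylidenedioxy)-8-(trifluoromethanesulfonyloxy)-17-norlabd-7-en-15-oate, via lithium enolate 22 (not isolated)
Conditions: LiN(SiMe3)2 (1.1 equiv), THF, −78 °C; then PhNTf2, −78 → 0 °C
Reagents that add atoms: N-phenylbis(trifluoromethanesulfonimide) (O=S(=O)(N(c1ccccc1)S(=O)(=O)C(F)(F)F)C(F)(F)F)
Why: Kinetic deprotonation at the unhindered C7 methylene (faster than at the C9 methine or α to the ester) and O-triflation give the Δ7 enol triflate without touching C9.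

Step 14
Reactants: 23 methyl (13S)-2α,3α-(isopropylidenedioxy)-8-(trifluoromethanesulfonyloxy)-17-norlabd-7-en-15-oate
Product: 24 methyl (13S)-2α,3α-(isopropylidenedioxy)labd-7-en-15-oate
Conditions: MeZnCl (2 M in THF, 2 equiv), Pd(PPh3)4 (0.05 equiv), THF, 50 °C
Reagents that add atoms: methylzinc chloride (C[Zn]Cl)
Why: Negishi cross-coupling of the alkenyl triflate installs C17 at C8 and keeps the double bond at C7=C8; the ester and acetonide tolerate the organozinc.

Step 15
Reactants: 24 methyl (13S)-2α,3α-(isopropylidenedioxy)labd-7-en-15-oate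
Product: 25 methyl (13S)-2α,3α-dihydroxylabd-7-en-15-oate
Conditions: AcOH/H2O/THF (3:1:1), 45 °C
Reagents that add atoms: none
Why: Mild aqueous acid hydrolysis of the acetonide, under which the trisubstituted alkene and the methyl ester should survive.

Step 16
Reactants: 25 methyl (13S)-2α,3α-dihydroxylabd-7-en-15-oate
Product: 26 methyl (13S)-2α-acetoxy-3α-hydroxylabd-7-en-15-oate, that is methyl (3S)-5-[(1S,4aR,6S,7R,8aR)-7-acetoxy-6-hydroxy-2,5,5,8a-tetramethyl-1,4,4a,5,6,7,8,8a-octahydronaphthalen-1-yl]-3-methylpentanoate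
Conditions: Ac2O (1.1 equiv), pyridine, CH2Cl2, 0 °C
Reagents that add atoms: acetic anhydride (CC(=O)OC(C)=O)
Why: Regioselective acylation: the equatorial C2 hydroxyl should be acetylated much faster than the axial C3 hydroxyl, which is neopentylic next to the C4 gem-dimethyl group.

Compound list
1 | 3-methylglutaric anhydride (4-methyloxane-2,6-dione) | CC1CC(=O)OC(=O)C1 | starting material
2 | (S)-5-methoxy-3-methyl-5-oxopentanoic acid | COC(=O)C[C@@H](C)CC(=O)O | intermediate
3 | methyl (S)-5-hydroxy-3-methylpentanoate | COC(=O)C[C@@H](C)CCO | intermediate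
4 | methyl (R)-5-iodo-3-methylpentanoate | COC(=O)C[C@@H](C)CCI | intermediate
5 | acrolein | C=CC=O | starting material
6 | prenylmagnesium chloride | CC(C)=CC[Mg]Cl | starting material
7 | rac-4,4-dimethylhexa-1,5-dien-3-ol | C=CC(O)C(C)(C)C=C | intermediate
8 | (S)-2,2-dimethyl-1-[(R)-oxiran-2-yl]but-3-en-1-ol | C=CC(C)(C)[C@H](O)[C@H]1CO1 | intermediate
9 | lithium acetylide ethylenediamine complex | [Li+].[C-]#C.NCCN | starting material
10 | (4S,5R)-3,3-dimethyloct-1-en-7-yne-4,5-diol | C=CC(C)(C)[C@H](O)[C@H](O)CC#C | intermediate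
11 | (4S,5R)-2,2-dimethyl-4-(2-methylbut-3-en-2-yl)-5-(prop-2-yn-1-yl)-1,3-dioxolane | C=CC(C)(C)[C@H](OC1(C)C)[C@H](O1)CC#C | intermediate
12 | (E)-alkenyl(dimethyl)alane from 11 (Al on C9, methyl on C10) | C=CC(C)(C)[C@H](OC1(C)C)[C@H](O1)C/C(C)=C/[Al](C)C | intermediate (not isolated)
13 | (4R,5S)-4-[(E)-3-iodo-2-methylprop-2-en-1-yl]-2,2-dimethyl-5-(2-methylbut-3-en-2-yl)-1,3-dioxolane | C=CC(C)(C)[C@H](OC1(C)C)[C@H](O1)C/C(C)=C/I | intermediate
14 | N-methoxy-N-methylacetamide | CC(=O)N(C)OC | starting material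
15 | (E)-alkenyllithium from 13 (Li on C9) | C=CC(C)(C)[C@H](OC1(C)C)[C@H](O1)C/C(C)=C/[Li] | intermediate (not isolated)
16 | (E)-5-[(4R,5S)-2,2-dimethyl-5-(2-methylbut-3-en-2-yl)-1,3-dioxolan-4-yl]-4-methylpent-3-en-2-one | C=CC(C)(C)[C@H](OC1(C)C)[C@H](O1)C/C(C)=C/C(C)=O | intermediate
17 | tert-butyl({(3E)-5-[(4R,5S)-2,2-dimethyl-5-(2-methylbut-3-en-2-yl)-1,3-dioxolan-4-yl]-4-methylpenta-1,3-dien-2-yl}oxy)dimethylsilane | C=CC(C)(C)[C@H](OC1(C)C)[C@H](O1)C/C(C)=C/C(=C)O[Si](C)(C)C(C)(C)C | intermediate
18 | 8-(tert-butyldimethylsilyloxy)-2α,3α-(isopropylidenedioxy)-4,4,10β-trimethyl-5αH-Δ8(9)-octalin (trans-fused) | C1=C(O[Si](C)(C)C(C)(C)C)CC[C@H]2C(C)(C)[C@H](OC3(C)C)[C@H](O3)C[C@]12C | intermediate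
19 | benzyltrimethylammonium C8(O)=C9 enolate from 18 | C1=C([O-])CC[C@H]2C(C)(C)[C@H](OC3(C)C)[C@H](O3)C[C@]12C.C[N+](C)(C)Cc1ccccc1 | intermediate (not isolated)
20 | methyl (13S)-2α,3α-(isopropylidenedioxy)-8-oxo-17-nor-9-epi-labdan-15-oate (9α side chain) | COC(=O)C[C@@H](C)CC[C@@H]1C(=O)CC[C@H]2C(C)(C)[C@H](OC3(C)C)[C@H](O3)C[C@]12C | intermediate (not isolated)
21 | methyl (13S)-2α,3α-(isopropylidenedioxy)-8-oxo-17-norlabdan-15-oate | COC(=O)C[C@@H](C)CC[C@H]1C(=O)CC[C@H]2C(C)(C)[C@H](OC3(C)C)[C@H](O3)C[C@]12C | intermediate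
22 | lithium Δ7-enolate of 21 | COC(=O)C[C@@H](C)CC[C@H]1C(O[Li])=CC[C@H]2C(C)(C)[C@H](OC3(C)C)[C@H](O3)C[C@]12C | intermediate (not isolated)
23 | methyl (13S)-2α,3α-(isopropylidenedioxy)-8-(trifluoromethanesulfonyloxy)-17-norlabd-7-en-15-oate | COC(=O)C[C@@H](C)CC[C@H]1C(OS(=O)(=O)C(F)(F)F)=CC[C@H]2C(C)(C)[C@H](OC3(C)C)[C@H](O3)C[C@]12C | intermediate
24 | methyl (13S)-2α,3α-(isopropylidenedioxy)labd-7-en-15-oate | COC(=O)C[C@@H](C)CC[C@H]1C(C)=CC[C@H]2C(C)(C)[C@H](OC3(C)C)[C@H](O3)C[C@]12C | intermediate
25 | methyl (13S)-2α,3α-dihydroxylabd-7-en-15-oate | COC(=O)C[C@@H](C)CC[C@H]1C(C)=CC[C@H]2C(C)(C)[C@H](O)[C@H](O)C[C@]12C | intermediate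
26 | methyl (13S)-2α-acetoxy-3α-hydroxylabd-7-en-15-oate | COC(=O)C[C@@H](C)CC[C@H]1C(C)=CC[C@H]2C(C)(C)[C@H](O)[C@H](OC(C)=O)C[C@]12C | target

Total step count: 16. Longest linear sequence: 13 steps (steps 4 to 16); the side-chain branch (steps 1 to 3) joins at step 12.

Steps most likely to fail

Step 11. The cycloaddition of an unactivated, neopentyl-flanked vinyl group onto a diene with an inside methyl may be too slow at temperatures the silyl dienol ether tolerates, and some material may leak through the syn transition state to the cis-fused ring system. The fallback sets out from 16 and comes back at 18; it makes the dienophile electron-poor with a traceless sulfone. Radical selenosulfonation of the terminal vinyl group of 16 (PhSO2SePh, AIBN, benzene, 80 °C) should give the selenosulfone adduct F1, and oxidation (H2O2, pyridine, CH2Cl2) with selenoxide syn-elimination the (E)-vinyl sulfone enone F2. Silylation as in step 10 gives the sulfonyl silyloxytriene F3, whose polarised intramolecular Diels–Alder reaction should run near 110 °C in toluene, with the sulfonyl group endo in the anti transition state, to the 6-phenylsulfonyl cycloadduct F4. Reductive desulfonylation (Na/Hg 5%, Na2HPO4, MeOH/THF, −20 °C) then returns 18.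

Step 12. C-alkylation at C9, which lies next to the quaternary C10, may lose to O-alkylation, to E2 elimination of the iodide or to simple protonation of the enolate. The fallback sets out from 18 and 3 and comes back at 21; it replaces the SN2 step by an aldol construction of C9–C11. Dess–Martin oxidation of 3 gives methyl (S)-3-methyl-5-oxopentanoate F5, and Mukaiyama aldol addition of 18 to it (BF3·OEt2, CH2Cl2, −78 °C) gives the β-hydroxy ketone F6 as a mixture at C9 and C11. Immediate mesylation and elimination (MsCl, Et3N, 0 °C; then DBU), before the δ-hydroxy ester can lactonise, give the exocyclic 9(11)-enone F7. Hydrogenation (H2, Pd/C, EtOAc) from the α-face, anti to the C10 methyl, then gives 21.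

Step 5. Epoxidation of a monosubstituted alkene next to a tert-alkyl carbinol is the slowest substrate class for the titanium tartrate catalyst, so conversion may stall and the discrimination between the enantiomers may erode. The fallback sets out from 6 and comes back at 8; it takes C2 from the chiral pool and sets C3 by substrate control. Reagent 6, transmetalated with ZnCl2, is added to commercial (R)-2,3-O-isopropylideneglyceraldehyde (THF, −78 °C); Felkin–Anh (anti) addition should give (S)-1-[(R)-2,2-dimethyl-1,3-dioxolan-4-yl]-2,2-dimethylbut-3-en-1-ol F8. Acetonide hydrolysis (aq. AcOH, 40 °C) gives (2R,3S)-4,4-dimethylhex-5-ene-1,2,3-triol F9, selective tosylation of the primary hydroxyl (TsCl, pyridine, 0 °C) the primary tosylate F10, and K2CO3 in MeOH closes the terminal epoxide with retention at C2 to give 8.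

Further compounds
F1 | step 11 | (E)-5-{(4R,5S)-2,2-dimethyl-5-[2-methyl-4-(phenylsulfonyl)-3-(phenylselanyl)butan-2-yl]-1,3-dioxolan-4-yl}-4-methylpent-3-en-2-one (epimers at the selenium-bearing carbon) | O=S(=O)(c1ccccc1)CC([Se]c1ccccc1)C(C)(C)[C@H](OC1(C)C)[C@H](O1)C/C(C)=C/C(C)=O
F2 | step 11 | (E)-5-{(4R,5S)-2,2-dimethyl-5-[(E)-2-methyl-4-(phenylsulfonyl)but-3-en-2-yl]-1,3-dioxolan-4-yl}-4-methylpent-3-en-2-one | O=S(=O)(c1ccccc1)/C=C/C(C)(C)[C@H](OC1(C)C)[C@H](O1)C/C(C)=C/C(C)=O
F3 | step 11 | tert-butyldimethylsilyl dienol ether of F2 (2-silyloxy-1,3-diene, E at C9=C10) | O=S(=O)(c1ccccc1)/C=C/C(C)(C)[C@H](OC1(C)C)[C@H](O1)C/C(C)=C/C(=C)O[Si](C)(C)C(C)(C)C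
F4 | step 11 | 6-(phenylsulfonyl) derivative of 18 (C6 configuration not defined) | C1=C(O[Si](C)(C)C(C)(C)C)CC(S(=O)(=O)c3ccccc3)[C@H]2C(C)(C)[C@H](OC3(C)C)[C@H](O3)C[C@]12C
F5 | step 12 | methyl (S)-3-methyl-5-oxopentanoate | COC(=O)C[C@@H](C)CC=O
F6 | step 12 | methyl (13S)-11-hydroxy-2α,3α-(isopropylidenedioxy)-8-oxo-17-norlabdan-15-oate (mixture at C9 and C11) | COC(=O)C[C@@H](C)CC(O)C1C(=O)CC[C@H]2C(C)(C)[C@H](OC3(C)C)[C@H](O3)C[C@]12C
F7 | step 12 | methyl (13S)-2α,3α-(isopropylidenedioxy)-8-oxo-17-norlabd-9(11)-en-15-oate (alkene geometry not defined) | COC(=O)C[C@@H](C)CC=C1C(=O)CC[C@H]2C(C)(C)[C@H](OC3(C)C)[C@H](O3)C[C@]12C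
F8 | step 5 | (S)-1-[(R)-2,2-dimethyl-1,3-dioxolan-4-yl]-2,2-dimethylbut-3-en-1-ol | C=CC(C)(C)[C@H](O)[C@H]1COC(C)(C)O1
F9 | step 5 | (2R,3S)-4,4-dimethylhex-5-ene-1,2,3-triol | C=CC(C)(C)[C@H](O)[C@H](O)CO
F10 | step 5 | (2R,3S)-2,3-dihydroxy-4,4-dimethylhex-5-en-1-yl 4-methylbenzenesulfonate | C=CC(C)(C)[C@H](O)[C@H](O)COS(=O)(=O)c1ccc(C)cc1
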